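**Plan**

- Retrosynthetic cuts: ester C1–OMe; dioxane O2–C3 (oxa-Michael) and C2=C3 (Wittig); O1–C6 (peroxide SN2 on a C6 sulfonate); oxolane O–C7 together with the C6 oxygen (Re(VII) syn-oxidative cyclisation of a C6=C7 alkene); C6=C7 itself (Wittig union of a C7–C24 lactol with a C3–C6 ylide); C11–C12 (Grignard/epoxide); the C17–C20 diene from a 1,3-diyne.
- Forward order: chain (Cadiot–Chodkiewicz, zinc reduction) → γ-lactone → lactol; union at C6–C7; the oxolane closes first (O–C7); the O–O unit is then put on C6, C1–C2 are added, and the 1,2-dioxane closes last at C3.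
- Enabling feature: C6 (dioxane carbon on O1) and C7 (oxolane C2) are vicinal C–O carbons, and the oxolane oxygen on C10 lies four atoms from C6. A C7 lactol therefore gives, on Z-olefination at C7, a bishomoallylic alcohol whose C6=C7 geometry encodes both stereocentres.
- Stereochemistry: C10 from L-glutamic acid (chiral pool); C7 (trans ring) and C6 (erythro) from the Z-alkene and C10 in the Re(VII) cyclisation; C6 is then inverted by the peroxide SN2 to the threo relation; C3 from the chair 6-exo oxa-Michael closure (trans, diequatorial).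

Key step: step 9

Remark: locants C1–C24 follow the carbon chain of the target (C1 = carboxyl carbon, C3 and C6 = dioxane carbons, C7 and C10 = oxolane carbons, C24 = vinyl terminus); lactol and peroxyacetal centres that are not stereocentres of the target are handled as epimer mixtures.

**Route**

Step 1
Reactants: 1 hex-1-en-5-yne
Product: 2 6-bromohex-1-en-5-yne
Conditions: NBS, AgNO3 (cat.), acetone, rt
Reagents that add atoms: N-bromosuccinimide, O=C1CCC(=O)N1Br
Why: Silver-catalysed electrophilic bromination of the terminal alkyne C–H should give the 1-bromoalkyne without touching the isolated alkene; no stereocentre is formed.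

Step 2
Reactants: 2 6-bromohex-1-en-5-yne; 3 hept-6-yn-1-ol
Product: 4 trideca-12-en-6,8-diyn-1-ol
Conditions: CuCl (cat.), NH2OH·HCl, 30% aq. n-BuNH2, Et2O, 0 °C
Reagents that add atoms: none
Why: Cadiot–Chodkiewicz coupling of the copper(I) acetylide of 3 with bromoalkyne 2 should give the unsymmetrical 1,3-diyne, the free hydroxyl and the alkene being tolerated; no stereocentre is formed.

Step 3
Reactants: 4 trideca-12-en-6,8-diyn-1-ol
Product: 5 (6Z,8Z)-trideca-6,8,12-trien-1-ol
Conditions: Zn(Cu/Ag), MeOH/H2O (1:1), 40 °C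
Reagents that add atoms: none
Why: Reduction with activated zinc in a protic medium reduces only conjugated triple bonds, each by cis delivery of two hydrogens, so the diyne should give the (Z,Z)-diene while the isolated terminal alkene stays untouched.

Step 4
Reactants: 5 (6Z,8Z)-trideca-6,8,12-trien-1-ol
Product: 6 (5Z,7Z)-13-bromotrideca-1,5,7-triene
Conditions: CBr4, PPh3, CH2Cl2, 0 °C
Reagents that add atoms: carbon tetrabromide, BrC(Br)(Br)Br
Why: Appel reaction, in which bromide displaces the alkoxyphosphonium ion at the primary carbon under neutral conditions that should not isomerise the diene.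

Step 5
Reactants: 7 [(2S)-5-oxooxolan-2-yl]methyl 4-methylbenzenesulfonate
Product: 8 methyl 3-[(2S)-oxiran-2-yl]propanoate
Conditions: NaOMe (1.0 equiv), MeOH, 0 °C → rt
Reagents that add atoms: sodium methoxide, C[O-].[Na+]
Why: Methoxide opens the lactone by transesterification and the freed alkoxide displaces the neighbouring primary tosylate (intramolecular Williamson reaction), so the stereocentre from L-glutamic acid is carried over untouched.

Step 6
Reactants: 6 (5Z,7Z)-13-bromotrideca-1,5,7-triene; 8 methyl 3-[(2S)-oxiran-2-yl]propanoate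
Product: 11 (5R)-5-[(7Z,9Z)-tetradeca-7,9,13-trien-1-yl]oxolan-2-one, via Grignard reagent 9 (not isolated), via hydroxy ester 10 (not isolated)
Conditions: Mg, THF, 40 °C; then CuI (10 mol %), 8 (0.8 equiv), THF, −40 → −10 °C; aq. NH4Cl; PPTS (cat.), CH2Cl2, rt
Reagents that add atoms: none
Why: Copper-catalysed SN2 opening of the terminal epoxide by the Grignard reagent at the unsubstituted carbon (faster than ester addition at −40 °C) and lactonisation of the γ-hydroxy ester should give the γ-lactone; the carbinol centre is not involved and becomes C10 (R).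

Step 7
Reactants: 11 (5R)-5-[(7Z,9Z)-tetradeca-7,9,13-trien-1-yl]oxolan-2-one
Product: 12 (5R)-5-[(7Z,9Z)-tetradeca-7,9,13-trien-1-yl]oxolan-2-ol
Conditions: DIBAL-H (1.1 equiv), CH2Cl2, −78 °C; Rochelle salt
Reagents that add atoms: none
Why: DIBAL-H half-reduction of a γ-lactone at −78 °C stops at the aluminium acetal and should give the lactol, with C10 unaffected.

Step 8
Reactants: 13 (4-bromobutoxy)(tert-butyl)dimethylsilane
Product: 14 {4-[(tert-butyldimethylsilyl)oxy]butyl}triphenylphosphonium bromide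
Conditions: PPh3, MeCN, reflux
Reagents that add atoms: triphenylphosphine, c1ccc(cc1)P(c1ccccc1)c1ccccc1
Why: SN2 quaternisation of triphenylphosphine by the primary bromide gives the phosphonium salt; the silyl ether is inert.

Step 9
Reactants: 12 (5R)-5-[(7Z,9Z)-tetradeca-7,9,13-trien-1-yl]oxolan-2-ol; 14 {4-[(tert-butyldimethylsilyl)oxy]butyl}triphenylphosphonium bromide
Product: 16 (4Z,8R,15Z,17Z)-1-[(tert-butyldimethylsilyl)oxy]docosa-4,15,17,21-tetraen-8-ol, via ylide 15 (not isolated)
Conditions: 14 (2.4 equiv), KHMDS (2.3 equiv), THF, −78 → 0 °C; then 12, −78 °C → rt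
Reagents that add atoms: none
Why: Under the basic conditions lactol 12 is in equilibrium with its open 4-oxido aldehyde, and the salt-free, non-stabilised ylide 15 adds to the C7 carbonyl to give kinetically the cis-oxaphosphetane, whose syn cycloreversion gives the (Z)-C6=C7 alkene and Ph3PO; the closest known reaction type is the Wittig olefination of γ-lactols with alkylidene ylides. The step closes no ring: it opens the lactol ring, so that the former ring oxygen reappears as the free C10 hydroxyl of a bishomoallylic alcohol, the substrate that step 10 needs. It creates no stereocentre; what it fixes is the Z geometry of C6=C7, which step 10 translates by syn addition into the erythro C6/C7 pair, while C10 controls the trans ring. The selectivity needed is Z over E at the new double bond, secured by the unstabilised ylide, the lithium-free potassium base and the low temperature. Chemoselectivity is not at stake, because the ylide partner carries only a silyl ether and the (Z,Z)-diene and terminal alkene of 12 do not react with ylides; one extra equivalent of ylide is consumed as base by the lactol hydroxyl.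

Step 10
Reactants: 16 (4Z,8R,15Z,17Z)-1-[(tert-butyldimethylsilyl)oxy]docosa-4,15,17,21-tetraen-8-ol
Product: 17 (1R)-4-[(tert-butyldimethylsilyl)oxy]-1-[(2S,5R)-5-[(7Z,9Z)-tetradeca-7,9,13-trien-1-yl]oxolan-2-yl]butan-1-ol
Conditions: Re2O7 (1.5 equiv), 2,6-lutidine, CH2Cl2, 0 °C → rt
Reagents that add atoms: dirhenium heptoxide, O=[Re](=O)(=O)O[Re](=O)(=O)=O
Why: Rhenium(VII) syn-oxidative cyclisation of a bishomoallylic alcohol, in which the C10 perrhenate ester adds its alkoxide oxygen and one oxo oxygen to the same face of the (Z)-alkene in the 5-exo mode, should give the erythro C6 carbinol/C7 ether pair and, through a chair-like transition state with the C10 chain pseudo-equatorial, the 2,5-trans oxolane, so that C7 (S) and C6 (R) are both set from C10; the remote diene and vinyl group have no hydroxyl within reach and should stay untouched.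

Step 11
Reactants: 17 (1R)-4-[(tert-butyldimethylsilyl)oxy]-1-[(2S,5R)-5-[(7Z,9Z)-tetradeca-7,9,13-trien-1-yl]oxolan-2-yl]butan-1-ol
Product: 18 (1R)-4-[(tert-butyldimethylsilyl)oxy]-1-[(2S,5R)-5-[(7Z,9Z)-tetradeca-7,9,13-trien-1-yl]oxolan-2-yl]butyl methanesulfonate
Conditions: MsCl, Et3N, CH2Cl2, 0 °C
Reagents that add atoms: methanesulfonyl chloride, CS(=O)(=O)Cl
Why: Sulfonylation of the secondary alcohol occurs at oxygen with retention at C6 and provides the leaving group for the inversion of step 13.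

Step 12
Reactants: 19 2,3-dimethylbut-2-ene
Product: 20 2-hydroperoxy-2-methoxypropane
Conditions: O3, MeOH/CH2Cl2, −78 °C
Reagents that add atoms: ozone, [O-][O+]=O; methanol, CO
Why: Ozonolysis in methanol, in which the carbonyl oxide of the Criegee fragmentation is trapped by the solvent to give the α-methoxy hydroperoxide beside acetone.

Step 13
Reactants: 18 (1R)-4-[(tert-butyldimethylsilyl)oxy]-1-[(2S,5R)-5-[(7Z,9Z)-tetradeca-7,9,13-trien-1-yl]oxolan-2-yl]butyl methanesulfonate; 20 2-hydroperoxy-2-methoxypropane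
Product: 21 tert-butyl{[(4S)-4-[(2-methoxypropan-2-yl)peroxy]-4-[(2S,5R)-5-[(7Z,9Z)-tetradeca-7,9,13-trien-1-yl]oxolan-2-yl]butyl]oxy}dimethylsilane
Conditions: 20 (3 equiv), CsOH·H2O (2.5 equiv), DMF, 0 °C → rt
Reagents that add atoms: none
Why: SN2 displacement of a secondary sulfonate by the caesium salt of an alkyl hydroperoxide (an α-effect nucleophile) should proceed with inversion, turning the (6R)-mesylate into the (6S)-peroxide that has the threo relation to C7 and carries the O–O unit as an acid-labile monoperoxyketal.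

Step 14
Reactants: 21 tert-butyl{[(4S)-4-[(2-methoxypropan-2-yl)peroxy]-4-[(2S,5R)-5-[(7Z,9Z)-tetradeca-7,9,13-trien-1-yl]oxolan-2-yl]butyl]oxy}dimethylsilane
Product: 22 (4S)-4-[(2-methoxypropan-2-yl)peroxy]-4-[(2S,5R)-5-[(7Z,9Z)-tetradeca-7,9,13-trien-1-yl]oxolan-2-yl]butan-1-ol
Conditions: TBAF, THF, 0 °C
Reagents that add atoms: none
Why: Fluoride-induced cleavage of the primary silyl ether; the dialkyl peroxyketal should be stable to fluoride at 0 °C.

Step 15
Reactants: 22 (4S)-4-[(2-methoxypropan-2-yl)peroxy]-4-[(2S,5R)-5-[(7Z,9Z)-tetradeca-7,9,13-trien-1-yl]oxolan-2-yl]butan-1-ol; 23 methyl (triphenylphosphoranylidene)acetate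
Product: 25 methyl (2E,6S)-6-[(2-methoxypropan-2-yl)peroxy]-6-[(2S,5R)-5-[(7Z,9Z)-tetradeca-7,9,13-trien-1-yl]oxolan-2-yl]hex-2-enoate, via aldehyde 24 (not isolated)
Conditions: Dess–Martin periodinane, pyridine, CH2Cl2, 0 °C → rt; then 23, rt
Reagents that add atoms: none
Why: Dess–Martin oxidation to the aldehyde followed in the same flask by Wittig olefination with the stabilised ylide should give the (E)-enoate that serves as acceptor for the ring closure; the pyridine buffer protects the peroxyketal and C6 is not touched.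

Step 16
Reactants: 25 methyl (2E,6S)-6-[(2-methoxypropan-2-yl)peroxy]-6-[(2S,5R)-5-[(7Z,9Z)-tetradeca-7,9,13-trien-1-yl]oxolan-2-yl]hex-2-enoate
Product: 27 methyl 2-[(3S,6S)-6-[(2S,5R)-5-[(7Z,9Z)-tetradeca-7,9,13-trien-1-yl]oxolan-2-yl]-1,2-dioxan-3-yl]acetate, via hydroperoxide 26 (not isolated)
Conditions: AcOH/THF/H2O (4:2:1), rt; evaporate; then Et2NH (0.5 equiv), CF3CH2OH, rt
Reagents that add atoms: none
Why: Mild acid hydrolysis of the monoperoxyketal frees the C6 hydroperoxide, which under amine catalysis should add to the enoate in a 6-exo-trig oxa-Michael reaction; C3 is set relative to C6 through a chair transition state with both substituents equatorial, which is also the thermodynamically preferred trans-3,6 dioxane, and protonation of the ester enolate outruns O–O cleavage.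

Step 17
Reactants: 27 methyl 2-[(3S,6S)-6-[(2S,5R)-5-[(7Z,9Z)-tetradeca-7,9,13-trien-1-yl]oxolan-2-yl]-1,2-dioxan-3-yl]acetate
Product: 28 2-[(3S,6S)-6-[(2S,5R)-5-[(7Z,9Z)-tetradeca-7,9,13-trien-1-yl]oxolan-2-yl]-1,2-dioxan-3-yl]acetic acid
Conditions: LiOH (3 equiv), THF/H2O (3:1), 0 °C; then 0.5 M HCl to pH 4, 0 °C
Reagents that add atoms: lithium hydroxide, [Li+].[OH-]
Why: Saponification of the methyl ester at 0 °C followed by mild acidification should give the acid; the dialkyl peroxide and the β-peroxy centre C3 are expected to survive the short, cold treatment.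

**Compound list**

1 | hex-1-en-5-yne | C=CCCC#C | starting material
2 | 6-bromohex-1-en-5-yne | C=CCCC#CBr | intermediate
3 | hept-6-yn-1-ol | C#CCCCCCO | starting material
4 | trideca-12-en-6,8-diyn-1-ol | OCCCCCC#CC#CCCC=C | intermediate
5 | (6Z,8Z)-trideca-6,8,12-trien-1-ol | OCCCCC/C=C\C=C/CCC=C | intermediate
6 | (5Z,7Z)-13-bromotrideca-1,5,7-triene | BrCCCCC/C=C\C=C/CCC=C | intermediate
7 | [(2S)-5-oxooxolan-2-yl]methyl 4-methylbenzenesulfonate | O=C1CC[C@@H](COS(=O)(=O)c2ccc(C)cc2)O1 | starting material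
8 | methyl 3-[(2S)-oxiran-2-yl]propanoate | COC(=O)CC[C@H]1CO1 | intermediate
9 | [(6Z,8Z)-trideca-6,8,12-trien-1-yl]magnesium bromide | Br[Mg]CCCCC/C=C\C=C/CCC=C | intermediate
10 | methyl (4R,11Z,13Z)-4-hydroxyoctadeca-11,13,17-trienoate | COC(=O)CC[C@H](O)CCCCCC/C=C\C=C/CCC=C | intermediate
11 | (5R)-5-[(7Z,9Z)-tetradeca-7,9,13-trien-1-yl]oxolan-2-one | C=CCC/C=C\C=C/CCCCCC[C@@H]1CCC(=O)O1 | intermediate
12 | (5R)-5-[(7Z,9Z)-tetradeca-7,9,13-trien-1-yl]oxolan-2-ol | C=CCC/C=C\C=C/CCCCCC[C@@H]1CCC(O)O1 | intermediate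
13 | (4-bromobutoxy)(tert-butyl)dimethylsilane | CC(C)(C)[Si](C)(C)OCCCCBr | starting material
14 | {4-[(tert-butyldimethylsilyl)oxy]butyl}triphenylphosphonium bromide | CC(C)(C)[Si](C)(C)OCCCC[P+](c1ccccc1)(c1ccccc1)c1ccccc1.[Br-] | intermediate
15 | {4-[(tert-butyldimethylsilyl)oxy]butylidene}triphenylphosphorane | CC(C)(C)[Si](C)(C)OCCCC=P(c1ccccc1)(c1ccccc1)c1ccccc1 | intermediate
16 | (4Z,8R,15Z,17Z)-1-[(tert-butyldimethylsilyl)oxy]docosa-4,15,17,21-tetraen-8-ol | C=CCC/C=C\C=C/CCCCCC[C@@H](O)CC/C=C\CCCO[Si](C)(C)C(C)(C)C | intermediate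
17 | (1R)-4-[(tert-butyldimethylsilyl)oxy]-1-[(2S,5R)-5-[(7Z,9Z)-tetradeca-7,9,13-trien-1-yl]oxolan-2-yl]butan-1-ol | C=CCC/C=C\C=C/CCCCCC[C@@H]1CC[C@@H]([C@H](O)CCCO[Si](C)(C)C(C)(C)C)O1 | intermediate
18 | (1R)-4-[(tert-butyldimethylsilyl)oxy]-1-[(2S,5R)-5-[(7Z,9Z)-tetradeca-7,9,13-trien-1-yl]oxolan-2-yl]butyl methanesulfonate | C=CCC/C=C\C=C/CCCCCC[C@@H]1CC[C@@H]([C@H](OS(C)(=O)=O)CCCO[Si](C)(C)C(C)(C)C)O1 | intermediate
19 | 2,3-dimethylbut-2-ene | CC(C)=C(C)C | starting material
20 | 2-hydroperoxy-2-methoxypropane | COC(C)(C)OO | intermediate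
21 | tert-butyl{[(4S)-4-[(2-methoxypropan-2-yl)peroxy]-4-[(2S,5R)-5-[(7Z,9Z)-tetradeca-7,9,13-trien-1-yl]oxolan-2-yl]butyl]oxy}dimethylsilane | C=CCC/C=C\C=C/CCCCCC[C@@H]1CC[C@@H]([C@@H](OOC(C)(C)OC)CCCO[Si](C)(C)C(C)(C)C)O1 | intermediate
22 | (4S)-4-[(2-methoxypropan-2-yl)peroxy]-4-[(2S,5R)-5-[(7Z,9Z)-tetradeca-7,9,13-trien-1-yl]oxolan-2-yl]butan-1-ol | C=CCC/C=C\C=C/CCCCCC[C@@H]1CC[C@@H]([C@@H](OOC(C)(C)OC)CCCO)O1 | intermediate
23 | methyl (triphenylphosphoranylidene)acetate | COC(=O)C=P(c1ccccc1)(c1ccccc1)c1ccccc1 | starting material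
24 | (4S)-4-[(2-methoxypropan-2-yl)peroxy]-4-[(2S,5R)-5-[(7Z,9Z)-tetradeca-7,9,13-trien-1-yl]oxolan-2-yl]butanal | C=CCC/C=C\C=C/CCCCCC[C@@H]1CC[C@@H]([C@@H](OOC(C)(C)OC)CCC=O)O1 | intermediate
25 | methyl (2E,6S)-6-[(2-methoxypropan-2-yl)peroxy]-6-[(2S,5R)-5-[(7Z,9Z)-tetradeca-7,9,13-trien-1-yl]oxolan-2-yl]hex-2-enoate | C=CCC/C=C\C=C/CCCCCC[C@@H]1CC[C@@H]([C@@H](OOC(C)(C)OC)CC/C=C/C(=O)OC)O1 | intermediate
26 | methyl (2E,6S)-6-hydroperoxy-6-[(2S,5R)-5-[(7Z,9Z)-tetradeca-7,9,13-trien-1-yl]oxolan-2-yl]hex-2-enoate | C=CCC/C=C\C=C/CCCCCC[C@@H]1CC[C@@H]([C@@H](OO)CC/C=C/C(=O)OC)O1 | intermediate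
27 | methyl 2-[(3S,6S)-6-[(2S,5R)-5-[(7Z,9Z)-tetradeca-7,9,13-trien-1-yl]oxolan-2-yl]-1,2-dioxan-3-yl]acetate | C=CCC/C=C\C=C/CCCCCC[C@@H]1CC[C@@H]([C@@H]2CC[C@@H](CC(=O)OC)OO2)O1 | intermediate
28 | 2-[(3S,6S)-6-[(2S,5R)-5-[(7Z,9Z)-tetradeca-7,9,13-trien-1-yl]oxolan-2-yl]-1,2-dioxan-3-yl]acetic acid | C=CCC/C=C\C=C/CCCCCC[C@@H]1CC[C@@H]([C@@H]2CC[C@@H](CC(=O)O)OO2)O1 | target

**Step count**

Total step count: 17. Longest linear sequence: 14 steps (steps 1–4, 6, 7, 9–11, 13–17).

**Steps most likely to fail**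

Step 13 (peroxide displacement). The bimolecular substitution at the β-oxygenated secondary carbon C6 may be slow, so that E2 elimination, base-induced fragmentation of the secondary peroxide formed, or participation of a neighbouring oxygen take over. The fallback makes this C–O bond intramolecularly. It sets out from mesylate 18. The silyl ether is removed with HF·pyridine (THF, 0 °C) to give the hydroxy mesylate F1, which is oxidised at once with Dess–Martin periodinane to the aldehyde mesylate F2. Acid-catalysed exchange with anhydrous hydrogen peroxide in methanol should give the methoxy hydroperoxide F3 (a hydroperoxyacetal, epimers at the acetal carbon). With KOtBu and 18-crown-6 in THF at 0 °C its peroxide anion should displace the C6 mesylate in a 6-exo-tet closure with inversion to give the methoxydioxane F4, in which C6 already has the S configuration. The acetate unit is then introduced at C3 through the peroxycarbenium ion (TMSOTf, 1-(tert-butyldimethylsilyloxy)-1-methoxyethene, CH2Cl2, −78 °C; Mukaiyama-type addition). This comes back to the route at ester 27; a C3 epimer, if formed, would be separated there.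

Step 16 (dioxane closure). Facial discrimination in the conjugate addition may be insufficient, so that the ring closes to a mixture of C3 epimers. The fallback changes the acceptor geometry and sets out from alcohol 22. After oxidation to aldehyde 24 as in step 15, a Still–Gennari olefination (methyl bis(2,2,2-trifluoroethyl)phosphonoacetate, KHMDS, 18-crown-6, THF, −78 °C) should give the (Z)-enoate F5. Hydrolysis with aqueous acetic acid frees the (Z)-hydroperoxide F6, which is closed with Et2NH in trifluoroethanol. With a (Z)-acceptor, allylic strain disfavours the chair that carries the side chain axial, as in the related oxa-Michael closures to tetrahydropyrans, so the diequatorial ring should dominate. The fallback comes back to the route at ester 27.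

Step 10 (oxidative cyclisation). Chemoselectivity may be lost through oxidation or acid-promoted isomerisation at the conjugated diene, or the trans selectivity of ring formation may erode. The fallback separates epoxidation from ring closure and sets out from alkenol 16. Vanadium-catalysed hydroxyl-directed epoxidation (VO(acac)2, t-BuOOH, CH2Cl2), which reaches only the alkene near the C10 hydroxyl, should give the cis-epoxide F7. Camphorsulfonic acid then induces 5-exo opening at C7 with inversion to the threo alcohol F8; a cis-ring isomer would be removed at this point. Mitsunobu inversion at C6 (4-nitrobenzoic acid, DIAD, PPh3) gives the nitrobenzoate F9, and methanolysis (K2CO3, MeOH) comes back to the route at alcohol 17.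

**Further compounds**

F1 | step 13 | (1R)-4-hydroxy-1-[(2S,5R)-5-[(7Z,9Z)-tetradeca-7,9,13-trien-1-yl]oxolan-2-yl]butyl methanesulfonate | C=CCC/C=C\C=C/CCCCCC[C@@H]1CC[C@@H]([C@H](OS(C)(=O)=O)CCCO)O1
F2 | step 13 | (1R)-4-oxo-1-[(2S,5R)-5-[(7Z,9Z)-tetradeca-7,9,13-trien-1-yl]oxolan-2-yl]butyl methanesulfonate | C=CCC/C=C\C=C/CCCCCC[C@@H]1CC[C@@H]([C@H](OS(C)(=O)=O)CCC=O)O1
F3 | step 13 | (1R)-4-hydroperoxy-4-methoxy-1-[(2S,5R)-5-[(7Z,9Z)-tetradeca-7,9,13-trien-1-yl]oxolan-2-yl]butyl methanesulfonate | C=CCC/C=C\C=C/CCCCCC[C@@H]1CC[C@@H]([C@H](OS(C)(=O)=O)CCC(OC)OO)O1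
F4 | step 13 | (2S,5R)-2-[(3S)-6-methoxy-1,2-dioxan-3-yl]-5-[(7Z,9Z)-tetradeca-7,9,13-trien-1-yl]oxolane | C=CCC/C=C\C=C/CCCCCC[C@@H]1CC[C@@H]([C@@H]2CCC(OC)OO2)O1
F5 | step 16 | methyl (2Z,6S)-6-[(2-methoxypropan-2-yl)peroxy]-6-[(2S,5R)-5-[(7Z,9Z)-tetradeca-7,9,13-trien-1-yl]oxolan-2-yl]hex-2-enoate | C=CCC/C=C\C=C/CCCCCC[C@@H]1CC[C@@H]([C@@H](OOC(C)(C)OC)CC/C=C\C(=O)OC)O1
F6 | step 16 | methyl (2Z,6S)-6-hydroperoxy-6-[(2S,5R)-5-[(7Z,9Z)-tetradeca-7,9,13-trien-1-yl]oxolan-2-yl]hex-2-enoate | C=CCC/C=C\C=C/CCCCCC[C@@H]1CC[C@@H]([C@@H](OO)CC/C=C\C(=O)OC)O1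
F7 | step 10 | (3R,10Z,12Z)-1-[(2R,3S)-3-{3-[(tert-butyldimethylsilyl)oxy]propyl}oxiran-2-yl]heptadeca-10,12,16-trien-3-ol | C=CCC/C=C\C=C/CCCCCC[C@@H](O)CC[C@H]1O[C@H]1CCCO[Si](C)(C)C(C)(C)C
F8 | step 10 | (1S)-4-[(tert-butyldimethylsilyl)oxy]-1-[(2S,5R)-5-[(7Z,9Z)-tetradeca-7,9,13-trien-1-yl]oxolan-2-yl]butan-1-ol | C=CCC/C=C\C=C/CCCCCC[C@@H]1CC[C@@H]([C@@H](O)CCCO[Si](C)(C)C(C)(C)C)O1
F9 | step 10 | (1R)-4-[(tert-butyldimethylsilyl)oxy]-1-[(2S,5R)-5-[(7Z,9Z)-tetradeca-7,9,13-trien-1-yl]oxolan-2-yl]butyl 4-nitrobenzoate | C=CCC/C=C\C=C/CCCCCC[C@@H]1CC[C@@H]([C@H](OC(=O)c2ccc(cc2)[N+](=O)[O-])CCCO[Si](C)(C)C(C)(C)C)O1
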